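**Retrosynthetic overview**
1. The last step removes four MOM groups from the tetra-MOM (2S)-flavanone. Rings A and B are bought as benzaldehydes, and ring C (the pyranone) is the only ring made.
2. Ring C is closed at C3–C4 by an Rh(I)/chiral bisphosphine intramolecular alkene hydroacylation of an achiral 2-(1-arylvinyloxy)benzaldehyde. The same event puts H on C2 and sets the only stereocentre; it is an isomerisation with no atom lost.
3. Enabling feature: C2 of ring C bears only O1 and ring B, and C3 is a bare CH2. C2=C3 can therefore be stored as a terminal 1,1-disubstituted aryl enol ether without allylic H, inside the 5-hexenal-type array O=C4(H)–C4a–C8a–O1–C2=C3. Ring A is symmetric about its C4a–C7 axis (the C5 and C8a oxygens are equivalent, as are the C6 and C8 prenyls), so either ortho oxygen can become O1. Both prenyls sit meta to C4a, the ring carbon that carries C4, and cannot reach C4.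
4. The enol ether comes from E2 loss of HCl from a racemic 2-chloro-1-arylethyl aryl ether, made by Mitsunobu union (O1–C2) of the A-ring phenol and the B-ring chlorohydrin. Both ether enantiomers pass through the one achiral alkene.
5. The A-ring phenol comes from double C-prenylation and bis-MOM protection of 2,4,6-trihydroxybenzaldehyde. The chlorohydrin comes from LiCH2Cl addition to MOM-protected 3,5-dihydroxybenzaldehyde.

Key step: step 7

Assumption: the sense of induction of the Rh/DTBM-SEGPHOS catalyst on this new alkene class cannot be derived safely by analogy. The two enantiomers of the ligand are equally available, and one is chosen by a test run so that (2S)-10 is formed.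

**Step 1**
Reactants: 1 2,4,6-trihydroxybenzaldehyde; 2 prenyl bromide (1-bromo-3-methylbut-2-ene)
Product: 3 2,4,6-trihydroxy-3,5-bis(3-methylbut-2-en-1-yl)benzaldehyde
Conditions: 2 (2.0 equiv), KOH (2.2 equiv), H2O, 0 °C → rt; then dilute HCl
Reagents that add atoms: none
Why: Aqueous-base C-alkylation of an acylphloroglucinol polyanion, the reaction type used for diprenylated acylphloroglucinols, in which the two free, symmetry-equivalent ring carbons C3 and C5 each take one prenyl group by SN2 and limiting bromide holds back geminal over-alkylation.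

**Step 2**
Reactants: 3 2,4,6-trihydroxy-3,5-bis(3-methylbut-2-en-1-yl)benzaldehyde
Product: 4 2-hydroxy-4,6-bis(methoxymethoxy)-3,5-bis(3-methylbut-2-en-1-yl)benzaldehyde
Conditions: MOMCl (2.3 equiv), i-Pr2NEt (3 equiv), CH2Cl2, 0 °C → rt
Reagents that add atoms: chloromethyl methyl ether (MOMCl), COCCl
Why: Williamson-type MOM protection in which the 4-OH and one of the two equivalent ortho-OH groups react while the last OH is held back by its hydrogen bond to the formyl oxygen, the known selectivity pattern of 2,4,6-trihydroxyaryl carbonyl compounds.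

**Step 3**
Reactants: 5 3,5-dihydroxybenzaldehyde
Product: 6 3,5-bis(methoxymethoxy)benzaldehyde
Conditions: MOMCl (2.5 equiv), i-Pr2NEt (3 equiv), CH2Cl2, 0 °C → rt
Reagents that add atoms: chloromethyl methyl ether (MOMCl), COCCl
Why: Routine Williamson-type MOM protection of two unhindered phenols, giving a base-stable B-ring building block.

**Step 4**
Reactants: 6 3,5-bis(methoxymethoxy)benzaldehyde
Product: 7 (±)-1-[3,5-bis(methoxymethoxy)phenyl]-2-chloroethan-1-ol
Conditions: ICH2Cl (1.5 equiv), MeLi·LiBr (1.4 equiv), THF, −78 °C; AcOH quench at −78 °C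
Reagents that add atoms: chloroiodomethane, ClCI
Why: Carbenoid 1,2-addition of chloromethyllithium, made in situ by I/Li exchange, to a non-enolisable aldehyde, with the cold acid quench stopping the alkoxide before epoxide closure; the carbinol centre is left racemic because step 6 erases it.

**Step 5**
Reactants: 4 2-hydroxy-4,6-bis(methoxymethoxy)-3,5-bis(3-methylbut-2-en-1-yl)benzaldehyde; 7 (±)-1-[3,5-bis(methoxymethoxy)phenyl]-2-chloroethan-1-ol
Product: 8 (±)-2-{1-[3,5-bis(methoxymethoxy)phenyl]-2-chloroethoxy}-4,6-bis(methoxymethoxy)-3,5-bis(3-methylbut-2-en-1-yl)benzaldehyde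
Conditions: PPh3, DIAD, toluene (concentrated), 0 °C → rt
Reagents that add atoms: none
Why: Mitsunobu etherification of an acidic salicylaldehyde-type phenol with a 2-chloro-1-arylethanol, in which SN2 at the activated benzylic carbon places the oxygen on the aryl-bearing carbon (O1–C2) while the aldehyde, the primary chloride and the prenyl groups are untouched and the racemic centre is irrelevant.

**Step 6**
Reactants: 8 (±)-2-{1-[3,5-bis(methoxymethoxy)phenyl]-2-chloroethoxy}-4,6-bis(methoxymethoxy)-3,5-bis(3-methylbut-2-en-1-yl)benzaldehyde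
Product: 9 2-({1-[3,5-bis(methoxymethoxy)phenyl]ethenyl}oxy)-4,6-bis(methoxymethoxy)-3,5-bis(3-methylbut-2-en-1-yl)benzaldehyde (achiral)
Conditions: KOt-Bu (1.5 equiv), THF, 0 °C → rt; chromatography on Et3N-deactivated silica
Reagents that add atoms: none
Why: E2 dehydrochlorination as in the classical aryl 2-chloroethyl ether to aryl vinyl ether synthesis, eased here by the benzylic α-oxy C–H and tolerated by the non-enolisable aldehyde and the MOM ethers, which merges both enantiomers of 8 into one achiral enol ether.

**Step 7**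
Reactants: 9 2-({1-[3,5-bis(methoxymethoxy)phenyl]ethenyl}oxy)-4,6-bis(methoxymethoxy)-3,5-bis(3-methylbut-2-en-1-yl)benzaldehyde
Product: 10 (2S)-2-[3,5-bis(methoxymethoxy)phenyl]-5,7-bis(methoxymethoxy)-6,8-bis(3-methylbut-2-en-1-yl)-2,3-dihydro-4H-chromen-4-one
Conditions: [Rh(cod)Cl]2 (5 mol %), DTBM-SEGPHOS (10 mol %, the enantiomer that gives the 2S configuration), NaBArF4 (10 mol %), 1,4-dioxane, 80 °C, Ar
Reagents that add atoms: none
Why: Proposed new method: cationic Rh(I) adds oxidatively into the formyl C–H bond of 9, the tethered C2=C3 alkene binds, the hydride migrates to the internal carbon C2 so that Rh stays on the terminal CH2 (C3) in a seven-membered acyl–alkyl rhodacycle, and C–C reductive elimination joins C3 to the acyl carbon C4. The closest known reaction type is the Rh/DTBM-SEGPHOS endo- and enantioselective hydroacylation of ortho-(2-substituted allyl)benzaldehydes to 3-substituted tetralones (the same 5-hexenal array with CH2 where 9 has O1), backed by the enantioselective hydroacylation of N-(1-substituted vinyl)indole-2-carbaldehydes (heteroatom-bound 1,1-disubstituted alkene) and of O- and S-tethered ortho-allyl-X-benzaldehydes to seven-membered ketones; an aryl 1-arylvinyl ether has not been used as the alkene, hence the label. Ring C closes in a formal 6-endo-trig mode. The single new stereocentre C2 is created in the hydride-transfer step on an achiral substrate, so the C2-symmetric bisphosphine alone decides which alkene face is bound and hydrometallated. Endo over exo closure (which would give a 2-aryl-2-methylbenzofuran-3-one) is secured by the 1,1-disubstitution of the alkene, since the exo path needs a tertiary Rh–C2 alkyl and a reductive elimination to a quaternary carbon, and alkene isomerisation, the usual side path, is impossible because C2 bears only O1 and ring B. The prenyl alkenes stay out because they are trisubstituted and meta to the acyl carbon, and the push–pull 2,4,6-trioxygenated aldehyde is too poor an electrophile for a Lewis-acid Prins-type closure to the flavylium level.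

**Step 8**
Reactants: 10 (2S)-2-[3,5-bis(methoxymethoxy)phenyl]-5,7-bis(methoxymethoxy)-6,8-bis(3-methylbut-2-en-1-yl)-2,3-dihydro-4H-chromen-4-one
Product: 11 (2S)-2-(3,5-dihydroxyphenyl)-5,7-dihydroxy-6,8-bis(3-methylbut-2-en-1-yl)-2,3-dihydro-4H-chromen-4-one (target)
Conditions: HCl (cat., ca. 0.5 M), MeOH, 40 °C, stopped at full conversion
Reagents that add atoms: none
Why: Acid-catalysed transacetalisation of aryl MOM ethers to dimethoxymethane, the usual last step for prenylated flavanones, run mild and short so that the prenyl groups do not cyclise onto the freed phenols; C2 is not touched because no base is present to open ring C by retro-oxa-Michael reaction.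

**Compound list**
1 | 2,4,6-trihydroxybenzaldehyde | O=Cc1c(O)cc(O)cc1O | starting material
2 | prenyl bromide (1-bromo-3-methylbut-2-ene) | CC(C)=CCBr | starting material
3 | 2,4,6-trihydroxy-3,5-bis(3-methylbut-2-en-1-yl)benzaldehyde | CC(C)=CCc1c(O)c(CC=C(C)C)c(O)c(C=O)c1O | intermediate
4 | 2-hydroxy-4,6-bis(methoxymethoxy)-3,5-bis(3-methylbut-2-en-1-yl)benzaldehyde | COCOc1c(CC=C(C)C)c(O)c(C=O)c(OCOC)c1CC=C(C)C | intermediate
5 | 3,5-dihydroxybenzaldehyde | O=Cc1cc(O)cc(O)c1 | starting material
6 | 3,5-bis(methoxymethoxy)benzaldehyde | COCOc1cc(C=O)cc(OCOC)c1 | intermediate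
7 | (±)-1-[3,5-bis(methoxymethoxy)phenyl]-2-chloroethan-1-ol | COCOc1cc(cc(OCOC)c1)C(O)CCl | intermediate
8 | (±)-2-{1-[3,5-bis(methoxymethoxy)phenyl]-2-chloroethoxy}-4,6-bis(methoxymethoxy)-3,5-bis(3-methylbut-2-en-1-yl)benzaldehyde | COCOc1c(CC=C(C)C)c(OC(CCl)c2cc(OCOC)cc(OCOC)c2)c(C=O)c(OCOC)c1CC=C(C)C | intermediate
9 | 2-({1-[3,5-bis(methoxymethoxy)phenyl]ethenyl}oxy)-4,6-bis(methoxymethoxy)-3,5-bis(3-methylbut-2-en-1-yl)benzaldehyde | COCOc1c(CC=C(C)C)c(OC(=C)c2cc(OCOC)cc(OCOC)c2)c(C=O)c(OCOC)c1CC=C(C)C | intermediate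
10 | (2S)-2-[3,5-bis(methoxymethoxy)phenyl]-5,7-bis(methoxymethoxy)-6,8-bis(3-methylbut-2-en-1-yl)-2,3-dihydro-4H-chromen-4-one | CC(C)=CCc1c(OCOC)c(CC=C(C)C)c2c(c1OCOC)C(=O)C[C@@H](c1cc(OCOC)cc(OCOC)c1)O2 | intermediate
11 | (2S)-2-(3,5-dihydroxyphenyl)-5,7-dihydroxy-6,8-bis(3-methylbut-2-en-1-yl)-2,3-dihydro-4H-chromen-4-one | CC(C)=CCc1c(O)c(CC=C(C)C)c2c(c1O)C(=O)C[C@@H](c1cc(O)cc(O)c1)O2 | target

**Total step count:** 8. **Longest linear sequence:** 6 (steps 1, 2, 5, 6, 7, 8; the branch 3, 4, 5, 6, 7, 8 is equally long).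

**Steps most likely to fail**

Step 7 (Proposed new method).
- The crowded acyl-rhodium hydride may decarbonylate.
- Insertion may occur in the exo sense.
- The rhodacycle may lose the β-aryloxide.
- Discrimination between the alkene faces may be weak.

The fallback uses known chemistry, sets out from 4 and 6, and comes back at 10.
- Aldehyde 4 is treated with MeMgBr (2.2 equiv, THF, −78 → 0 °C) to give 1-[2-hydroxy-4,6-bis(methoxymethoxy)-3,5-diprenylphenyl]ethan-1-ol F1.
- This is oxidised at once (MnO2, CH2Cl2) to 1-[2-hydroxy-4,6-bis(methoxymethoxy)-3,5-diprenylphenyl]ethan-1-one F2.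
- Claisen–Schmidt condensation with 6 (KOH, EtOH, rt) should give the (E)-2'-hydroxychalcone F3.
- Oxa-Michael cyclisation (NaOAc, EtOH, reflux) gives the racemic tetra-MOM flavanone F4.
- Kinetic resolution by asymmetric transfer hydrogenation follows (Cp*RhCl(TsDPEN), HCO2H/Et3N, EtOAc), using the catalyst antipode that consumes the (2R)-ketone. It converts the unwanted enantiomer into the cis-(2R,4R)-flavan-4-ol F5 and leaves 10, which is separated by chromatography.

Step 5.
- Substitution may be sluggish at the crowded, hydrogen-bonded phenol.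
- The activated alcohol may instead be lost by elimination.

The fallback sets out from 6 and 4 and comes back at 9, bypassing 8. It replaces alkylation by acylation and carbonyl methylenation.
- Pinnick oxidation of 6 (NaClO2, NaH2PO4, 2-methylbut-2-ene, t-BuOH/H2O) gives 3,5-bis(methoxymethoxy)benzoic acid F6.
- Steglich-type esterification with 4 (EDC, DMAP, CH2Cl2) gives the aryl benzoate F7.
- The formyl group is masked (HC(OMe)3, cat. PPTS, MeOH, rt) as the dimethyl acetal ester F8.
- Petasis methylenation (Cp2TiMe2, toluene, 70 °C) turns the aryl ester into the acetal enol ether F9.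
- The very labile electron-rich acetal is then hydrolysed selectively (cat. PPTS, wet acetone, 0 °C) to 9.

Step 8.
- The prenyl groups may cyclise under acid onto the freed ortho phenols.
- C2 may slowly epimerise on prolonged heating.

The fallback sets out from 10 and comes back at 11, and it avoids Brønsted acid. The acetals are exchanged for silyl ethers (TMSOTf, 2,2'-bipyridyl, MeCN, 0 °C) to give the tetrakis(trimethylsilyl) ether F10. This is hydrolysed by adding water at rt.

**Further compounds**
F1 | step 7 | 1-[2-hydroxy-4,6-bis(methoxymethoxy)-3,5-diprenylphenyl]ethan-1-ol (racemic) | COCOc1c(CC=C(C)C)c(O)c(C(C)O)c(OCOC)c1CC=C(C)C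
F2 | step 7 | 1-[2-hydroxy-4,6-bis(methoxymethoxy)-3,5-diprenylphenyl]ethan-1-one | COCOc1c(CC=C(C)C)c(O)c(C(C)=O)c(OCOC)c1CC=C(C)C
F3 | step 7 | (E)-2'-hydroxy-3,5,4',6'-tetrakis(methoxymethoxy)-3',5'-diprenylchalcone | COCOc1c(CC=C(C)C)c(O)c(C(=O)/C=C/c2cc(OCOC)cc(OCOC)c2)c(OCOC)c1CC=C(C)C
F4 | step 7 | racemic tetra-MOM flavanone (rac-10) | CC(C)=CCc1c(OCOC)c(CC=C(C)C)c2c(c1OCOC)C(=O)CC(c1cc(OCOC)cc(OCOC)c1)O2
F5 | step 7 | cis-(2R,4R)-tetra-MOM flavan-4-ol | CC(C)=CCc1c(OCOC)c(CC=C(C)C)c2c(c1OCOC)[C@H](O)C[C@H](c1cc(OCOC)cc(OCOC)c1)O2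
F6 | step 5 | 3,5-bis(methoxymethoxy)benzoic acid | COCOc1cc(cc(OCOC)c1)C(=O)O
F7 | step 5 | 2-formyl-3,5-bis(methoxymethoxy)-4,6-diprenylphenyl 3,5-bis(methoxymethoxy)benzoate | COCOc1c(CC=C(C)C)c(OC(=O)c2cc(OCOC)cc(OCOC)c2)c(C=O)c(OCOC)c1CC=C(C)C
F8 | step 5 | 2-(dimethoxymethyl)-3,5-bis(methoxymethoxy)-4,6-diprenylphenyl 3,5-bis(methoxymethoxy)benzoate | COCOc1c(CC=C(C)C)c(OC(=O)c2cc(OCOC)cc(OCOC)c2)c(C(OC)OC)c(OCOC)c1CC=C(C)C
F9 | step 5 | dimethyl acetal of 9 | COCOc1c(CC=C(C)C)c(OC(=C)c2cc(OCOC)cc(OCOC)c2)c(C(OC)OC)c(OCOC)c1CC=C(C)C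
F10 | step 8 | (2S)-tetrakis(trimethylsilyl) ether of 11 | CC(C)=CCc1c(O[Si](C)(C)C)c(CC=C(C)C)c2c(c1O[Si](C)(C)C)C(=O)C[C@@H](c1cc(O[Si](C)(C)C)cc(O[Si](C)(C)C)c1)O2
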